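## Retrosynthetic overview

- The target is the 15-O-(3-phenylpropanoyl) ester of (13S)-labdane-8α,15-diol. The ester is cut last; before it, the C20 methyl goes back to a C10 ester, C7H2 to a C7 ketone, and the C8 carbinol (8α-OH, C17) to enolate chemistry at C8.
- The strategy rests on the hindered C9–C10 bond of ring B, between the quaternary ring-fusion carbon C10 and the side-chain-bearing C9. Cutting it together with C5=C6 (retro-Robinson) gives a ring A keto ester (C1–C5, C10, C18–C20) and an acyclic enone (C6–C9, C11–C16).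
- The enone is ozonised (S)-citronellol (source of C13) lengthened by an acetonyl Wittig unit; the keto ester is carbomethoxylated 2,2-dimethylcyclohexanone.
- Ring order: ring A is bought; ring B is closed in one operation (C9–C10 by Michael addition, then C5–C6 by aldol condensation). C8 and C5 are then set by substrate control.

Key step: step 5

Remarks: labdane numbering is used for all ring compounds; β is the face of C20. O15 is carried as a triisopropylsilyl ether, because ring B is closed in hot acid. The pseudoenantiomer of the cinchona amine that gives the (9S,10S) sense at C9/C10 is used in step 5.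

## Route

Step 1
Reactants: 1 2,2-dimethylcyclohexanone
Product: 2 methyl 3,3-dimethyl-2-oxocyclohexane-1-carboxylate
Conditions: NaH (2.2 equiv), (MeO)2CO, THF, reflux; aq. HCl work-up
Reagents that add atoms: dimethyl carbonate, COC(=O)OC
Why: Claisen-type C-acylation (carbomethoxylation) of the sodium enolate, which can form only on the CH2 side because the other α-carbon is quaternary, and deprotonation of the product β-keto ester drives the equilibrium.

Step 2
Reactants: 3 (S)-citronellol
Product: 4 {[(3S)-3,7-dimethyloct-6-en-1-yl]oxy}triisopropylsilane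
Conditions: iPr3SiCl, imidazole, DMF, rt
Reagents that add atoms: chlorotriisopropylsilane, CC(C)[Si](Cl)(C(C)C)C(C)C
Why: Imidazole-promoted silyl ether formation at the primary alcohol leaves the C13 stereocentre of citronellol untouched.

Step 3
Reactants: 4 {[(3S)-3,7-dimethyloct-6-en-1-yl]oxy}triisopropylsilane
Product: 6 (4S)-4-methyl-6-(triisopropylsilyloxy)hexanal, via ozonide 5 (not isolated)
Conditions: O3, CH2Cl2, −78 °C; then PPh3, −78 °C to rt
Reagents that add atoms: ozone, [O-][O+]=O
Why: Ozonolysis of the only alkene and reductive cleavage of ozonide 5 with PPh3 give the aldehyde and acetone without touching the silyl ether or the stereocentre.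

Step 4
Reactants: 6 (4S)-4-methyl-6-(triisopropylsilyloxy)hexanal; 7 1-(triphenylphosphoranylidene)propan-2-one
Product: 8 (3E,7S)-7-methyl-9-(triisopropylsilyloxy)non-3-en-2-one
Conditions: toluene, 90 °C
Reagents that add atoms: none
Why: Wittig olefination with a ketone-stabilised ylide is E-selective and tolerates the silyl ether.

Step 5
Reactants: 2 methyl 3,3-dimethyl-2-oxocyclohexane-1-carboxylate; 8 (3E,7S)-7-methyl-9-(triisopropylsilyloxy)non-3-en-2-one
Product: 11 methyl (13S)-7-oxo-15-(triisopropylsilyloxy)-17-norlabd-5-en-20-oate, via Michael adduct 9 (not isolated), via ketol 10 (not isolated)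
Conditions: 9-amino-9-deoxy-epi-quinidine or 9-amino-9-deoxy-epi-quinine (20 mol%, pseudoenantiomer chosen for the configuration of adduct 9), PhCO2H (40 mol%), toluene, 40 °C; after consumption of 8: TsOH·H2O (50 mol%), reflux, Dean–Stark
Reagents that add atoms: none
Why: The primary amine condenses with enone 8 to an s-trans E-iminium ion while its protonated quinuclidine and the benzoate hold the enol of keto ester 2, whose only nucleophilic carbon is C10 because C4 is quaternary, so C10 adds to C9 and hydrolysis releases diketo ester 9 (amine-catalysed asymmetric Michael addition of a cyclic β-keto ester to a β-substituted enone). Once TsOH has taken over, the methyl ketone enolises toward C6 and attacks the protonated C5 ketone in a 6-(enolendo)-exo-trig aldol addition that closes ring B as ketol 10, and dehydration, possible only through a C6 hydrogen since C4 and C10 are quaternary, gives the C5=C6 enone 11 (Robinson annulation). C9 and C10 are both created in the C9–C10 bond formation under catalyst control: the cinchona scaffold covers one face of the iminium ion and presents one face of the bound enol, and the open synclinal arrangement on the E-enone should place C11 cis to the ester carbon C20; C13 comes unchanged from citronellol, so any mismatched adduct is a separable diastereomer. The step needs 1,4- rather than 1,2-addition and C- rather than O-alkylation, which iminium activation of a soft hydrogen-bonded enol secures, and it needs the amine not to be trapped as an enamino ester, which the C4 gem-dimethyl group next to the C5 ketone prevents. Ring closure is run in acid because base would invite retro-Michael loss of the C9 configuration, retro-Claisen opening of ring A and Claisen attack of C6 on the ester.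

Step 6
Reactants: 11 methyl (13S)-7-oxo-15-(triisopropylsilyloxy)-17-norlabd-5-en-20-oate
Product: 13 methyl (13S)-7-oxo-15-(triisopropylsilyloxy)labd-5-en-20-oate (C8 epimers), via lithium dienolate 12 (not isolated)
Conditions: LiN(iPr)2 (1.1 equiv), THF, −78 °C; MeI, DMPU, −78 to −30 °C
Reagents that add atoms: iodomethane, CI
Why: Kinetic enolate alkylation is regiospecific because C8 is the only enolisable position of 11 (C4 and C10 are quaternary, so there is no γ-hydrogen), and the new C8 centre (8α-methyl expected, anti to the β-face ester and side chain) is erased in the next step.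

Step 7
Reactants: 13 methyl (13S)-7-oxo-15-(triisopropylsilyloxy)labd-5-en-20-oate (C8 epimers)
Product: 15 methyl (13S)-8α-hydroxy-7-oxo-15-(triisopropylsilyloxy)labd-5-en-20-oate, via potassium dienolate 14 (not isolated)
Conditions: KN(SiMe3)2 (1.3 equiv), THF, −78 to −40 °C; 3-phenyl-2-(phenylsulfonyl)oxaziridine, −78 °C; aq. NH4Cl
Reagents that add atoms: 3-phenyl-2-(phenylsulfonyl)oxaziridine, O=S(=O)(c1ccccc1)N1OC1c1ccccc1
Why: Davis enolate hydroxylation of dienolate 14, planar at C8, should deliver oxygen to the α-face, anti to the C10 ester (1,3 to C8) and the C9 side chain on the β-face, which gives 8α-OH with C17 β.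

Step 8
Reactants: 15 methyl (13S)-8α-hydroxy-7-oxo-15-(triisopropylsilyloxy)labd-5-en-20-oate
Product: 16 methyl (13S)-8α-hydroxy-7-oxo-15-(triisopropylsilyloxy)labdan-20-oate
Conditions: H2 (4 atm), 10% Pd/C, EtOAc, rt
Reagents that add atoms: none
Why: Heterogeneous catalytic hydrogenation of the enone C5=C6 bond should occur from the α-face, because the β-face carries three syn-axial groups (C4 β-methyl, C10 ester, C8 methyl), which sets 5α-H (trans ring fusion) and leaves ketone, ester and silyl ether intact.

Step 9
Reactants: 16 methyl (13S)-8α-hydroxy-7-oxo-15-(triisopropylsilyloxy)labdan-20-oate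
Product: 17 methyl (13S)-7-oxo-8α-(triethylsilyloxy)-15-(triisopropylsilyloxy)labdan-20-oate
Conditions: Et3SiOTf, 2,6-lutidine, CH2Cl2, −78 to 0 °C
Reagents that add atoms: triethylsilyl trifluoromethanesulfonate, CC[Si](CC)(CC)OS(=O)(=O)C(F)(F)F
Why: Silyl triflate silylation of the hindered tertiary alcohol masks the C8 hydroxyl, which as a free alkoxide next to the enol triflate of step 10 could attack its sulfur.

Step 10
Reactants: 17 methyl (13S)-7-oxo-8α-(triethylsilyloxy)-15-(triisopropylsilyloxy)labdan-20-oate
Product: 19 methyl (13S)-8α-(triethylsilyloxy)-7-(trifluoromethylsulfonyloxy)-15-(triisopropylsilyloxy)labd-6-en-20-oate, via potassium enolate 18 (not isolated)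
Conditions: KN(SiMe3)2 (1.3 equiv), THF, −78 °C; PhNTf2, −78 to 0 °C; aq. NH4Cl
Reagents that add atoms: N-phenylbis(trifluoromethanesulfonimide), O=S(=O)(N(c1ccccc1)S(=O)(=O)C(F)(F)F)C(F)(F)F
Why: Enol triflate formation is regiospecific because C6 carries the only α-hydrogens of ketone 17, so the C6=C7 enolate 18 is trapped on oxygen by the triflimide.

Step 11
Reactants: 19 methyl (13S)-8α-(triethylsilyloxy)-7-(trifluoromethylsulfonyloxy)-15-(triisopropylsilyloxy)labd-6-en-20-oate
Product: 20 methyl (13S)-8α-(triethylsilyloxy)-15-(triisopropylsilyloxy)labd-6-en-20-oate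
Conditions: Pd(OAc)2 (5 mol%), PPh3, Bu3N, HCO2H, DMF, 60 °C
Reagents that add atoms: none
Why: Palladium-catalysed formate reduction of a vinyl triflate (oxidative addition of C7–OTf to zerovalent palladium formed from Pd(OAc)2 and PPh3, formate exchange, decarboxylation, reductive elimination) replaces OTf by H and so removes the C7 oxygen without touching the ester or silyl ethers.

Step 12
Reactants: 20 methyl (13S)-8α-(triethylsilyloxy)-15-(triisopropylsilyloxy)labd-6-en-20-oate
Product: 21 methyl (13S)-8α-(triethylsilyloxy)-15-(triisopropylsilyloxy)labdan-20-oate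
Conditions: H2 (1 atm), 10% Pd/C, EtOAc, rt
Reagents that add atoms: none
Why: Catalytic hydrogenation of the cis-disubstituted C6=C7 alkene creates no stereocentre and leaves the allylic silyl ether in place under neutral conditions.

Step 13
Reactants: 21 methyl (13S)-8α-(triethylsilyloxy)-15-(triisopropylsilyloxy)labdan-20-oate
Product: 22 (13S)-8α-(triethylsilyloxy)-15-(triisopropylsilyloxy)labdan-20-ol
Conditions: LiAlH4, THF, 0 °C to reflux
Reagents that add atoms: none
Why: Hydride reduction of the neopentyl ester with LiAlH4, a small nucleophilic hydride that can reach the axial C20 carbonyl, gives the primary alcohol while both silyl ethers are stable.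

Step 14
Reactants: 22 (13S)-8α-(triethylsilyloxy)-15-(triisopropylsilyloxy)labdan-20-ol
Product: 23 (13S)-8α-(triethylsilyloxy)-15-(triisopropylsilyloxy)labdan-20-al
Conditions: Dess–Martin periodinane, NaHCO3, CH2Cl2, rt
Reagents that add atoms: none
Why: Dess–Martin oxidation of the only free alcohol stops at the non-enolisable neopentyl aldehyde.

Step 15
Reactants: 23 (13S)-8α-(triethylsilyloxy)-15-(triisopropylsilyloxy)labdan-20-al
Product: 24 (13S)-8α,15-dihydroxylabdan-20-al
Conditions: Bu4NF (excess), THF, rt to 50 °C; aq. NH4Cl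
Reagents that add atoms: none
Why: Fluoride-driven cleavage of both silyl ethers (Si–F bond formation) is placed before the hot alkaline step so that one defined diol aldehyde enters it, and the aldehyde, having no α-hydrogen, is stable to the basic fluoride.

Step 16
Reactants: 24 (13S)-8α,15-dihydroxylabdan-20-al
Product: 26 (13S)-labdane-8α,15-diol, via hydrazone 25 (not isolated)
Conditions: N2H4·H2O, KOH, diethylene glycol, 130 °C then 200 °C
Reagents that add atoms: none
Why: Wolff–Kishner reduction (Huang-Minlon procedure) of the angular aldehyde through hydrazone 25 gives the C20 methyl group, and the C8 hydroxyl, being γ and trans to the carbonyl, can neither eliminate nor form a lactol.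

Step 17
Reactants: 26 (13S)-labdane-8α,15-diol; 27 3-phenylpropanoic acid
Product: 28 (13S)-8α-hydroxylabdan-15-yl 3-phenylpropanoate
Conditions: EDC·HCl, DMAP (cat.), CH2Cl2, 0 °C to rt
Reagents that add atoms: none
Why: Steglich esterification (carbodiimide/DMAP acylation) is selective for the primary C15 hydroxyl because the tertiary C8 hydroxyl, flanked by the axial C17 methyl and C9, does not acylate under these conditions.

## Compound list

1 | 2,2-dimethylcyclohexan-1-one | CC1(C)CCCCC1=O | starting material
2 | methyl 3,3-dimethyl-2-oxocyclohexane-1-carboxylate (racemic, enolisable; fragment 1) | COC(=O)C1CCCC(C)(C)C1=O | intermediate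
3 | (S)-citronellol, (3S)-3,7-dimethyloct-6-en-1-ol | C[C@H](CCO)CCC=C(C)C | starting material
4 | {[(3S)-3,7-dimethyloct-6-en-1-yl]oxy}triisopropylsilane | C[C@H](CCO[Si](C(C)C)(C(C)C)C(C)C)CCC=C(C)C | intermediate
5 | ozonide, 3,3-dimethyl-5-[(3S)-3-methyl-5-(triisopropylsilyloxy)pentyl]-1,2,4-trioxolane (not isolated) | C[C@H](CCO[Si](C(C)C)(C(C)C)C(C)C)CCC1OOC(C)(C)O1 | intermediate
6 | (4S)-4-methyl-6-(triisopropylsilyloxy)hexanal | C[C@H](CCO[Si](C(C)C)(C(C)C)C(C)C)CCC=O | intermediate
7 | 1-(triphenylphosphoranylidene)propan-2-one | CC(=O)C=P(c1ccccc1)(c1ccccc1)c1ccccc1 | starting material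
8 | (3E,7S)-7-methyl-9-(triisopropylsilyloxy)non-3-en-2-one (fragment 2) | C[C@H](CCO[Si](C(C)C)(C(C)C)C(C)C)CC/C=C/C(C)=O | intermediate
9 | Michael adduct, methyl (1S)-3,3-dimethyl-1-[(4S,7S)-7-methyl-2-oxo-9-(triisopropylsilyloxy)nonan-4-yl]-2-oxocyclohexane-1-carboxylate (not isolated) | C[C@H](CCO[Si](C(C)C)(C(C)C)C(C)C)CC[C@@H](CC(C)=O)[C@@]1(C(=O)OC)CCCC(C)(C)C1=O | intermediate
10 | ketol, methyl (13S)-5-hydroxy-7-oxo-15-(triisopropylsilyloxy)-17-norlabdan-20-oate, C5 configuration open (not isolated) | C[C@H](CCO[Si](C(C)C)(C(C)C)C(C)C)CC[C@H]1CC(=O)CC2(O)C(C)(C)CCC[C@]12C(=O)OC | intermediate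
11 | methyl (9S,10S,13S)-7-oxo-15-(triisopropylsilyloxy)-17-norlabd-5-en-20-oate (C9 side chain β, C10 ester β) | C[C@H](CCO[Si](C(C)C)(C(C)C)C(C)C)CC[C@H]1CC(=O)C=C2C(C)(C)CCC[C@]12C(=O)OC | intermediate
12 | lithium 5,7-dienolate of 11 (not isolated) | C[C@H](CCO[Si](C(C)C)(C(C)C)C(C)C)CC[C@H]1C=C(O[Li])C=C2C(C)(C)CCC[C@]12C(=O)OC | intermediate
13 | methyl (13S)-7-oxo-15-(triisopropylsilyloxy)labd-5-en-20-oate, C8 epimers (8α-methyl expected to predominate) | C[C@H](CCO[Si](C(C)C)(C(C)C)C(C)C)CC[C@H]1C(C)C(=O)C=C2C(C)(C)CCC[C@]12C(=O)OC | intermediate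
14 | potassium 5,7-dienolate of 13 (not isolated) | C[C@H](CCO[Si](C(C)C)(C(C)C)C(C)C)CC[C@H]1C(C)=C(O[K])C=C2C(C)(C)CCC[C@]12C(=O)OC | intermediate
15 | methyl (13S)-8α-hydroxy-7-oxo-15-(triisopropylsilyloxy)labd-5-en-20-oate (C17 β) | C[C@H](CCO[Si](C(C)C)(C(C)C)C(C)C)CC[C@H]1[C@](C)(O)C(=O)C=C2C(C)(C)CCC[C@]12C(=O)OC | intermediate
16 | methyl (13S)-8α-hydroxy-7-oxo-15-(triisopropylsilyloxy)labdan-20-oate (5α-H) | C[C@H](CCO[Si](C(C)C)(C(C)C)C(C)C)CC[C@H]1[C@](C)(O)C(=O)C[C@H]2C(C)(C)CCC[C@]12C(=O)OC | intermediate
17 | methyl (13S)-7-oxo-8α-(triethylsilyloxy)-15-(triisopropylsilyloxy)labdan-20-oate | C[C@H](CCO[Si](C(C)C)(C(C)C)C(C)C)CC[C@H]1[C@](C)(O[Si](CC)(CC)CC)C(=O)C[C@H]2C(C)(C)CCC[C@]12C(=O)OC | intermediate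
18 | potassium 6-en-7-olate of 17 (not isolated) | C[C@H](CCO[Si](C(C)C)(C(C)C)C(C)C)CC[C@H]1[C@](C)(O[Si](CC)(CC)CC)C(O[K])=C[C@H]2C(C)(C)CCC[C@]12C(=O)OC | intermediate
19 | methyl (13S)-8α-(triethylsilyloxy)-7-(trifluoromethylsulfonyloxy)-15-(triisopropylsilyloxy)labd-6-en-20-oate | C[C@H](CCO[Si](C(C)C)(C(C)C)C(C)C)CC[C@H]1[C@](C)(O[Si](CC)(CC)CC)C(OS(=O)(=O)C(F)(F)F)=C[C@H]2C(C)(C)CCC[C@]12C(=O)OC | intermediate
20 | methyl (13S)-8α-(triethylsilyloxy)-15-(triisopropylsilyloxy)labd-6-en-20-oate | C[C@H](CCO[Si](C(C)C)(C(C)C)C(C)C)CC[C@H]1[C@](C)(O[Si](CC)(CC)CC)C=C[C@H]2C(C)(C)CCC[C@]12C(=O)OC | intermediate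
21 | methyl (13S)-8α-(triethylsilyloxy)-15-(triisopropylsilyloxy)labdan-20-oate | C[C@H](CCO[Si](C(C)C)(C(C)C)C(C)C)CC[C@H]1[C@](C)(O[Si](CC)(CC)CC)CC[C@H]2C(C)(C)CCC[C@]12C(=O)OC | intermediate
22 | (13S)-8α-(triethylsilyloxy)-15-(triisopropylsilyloxy)labdan-20-ol | C[C@H](CCO[Si](C(C)C)(C(C)C)C(C)C)CC[C@H]1[C@](C)(O[Si](CC)(CC)CC)CC[C@H]2C(C)(C)CCC[C@]12CO | intermediate
23 | (13S)-8α-(triethylsilyloxy)-15-(triisopropylsilyloxy)labdan-20-al | C[C@H](CCO[Si](C(C)C)(C(C)C)C(C)C)CC[C@H]1[C@](C)(O[Si](CC)(CC)CC)CC[C@H]2C(C)(C)CCC[C@]12C=O | intermediate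
24 | (13S)-8α,15-dihydroxylabdan-20-al | C[C@H](CCO)CC[C@H]1[C@](C)(O)CC[C@H]2C(C)(C)CCC[C@]12C=O | intermediate
25 | hydrazone of 24 at C20 (not isolated) | C[C@H](CCO)CC[C@H]1[C@](C)(O)CC[C@H]2C(C)(C)CCC[C@]12C=NN | intermediate
26 | (13S)-labdane-8α,15-diol, (5S,8R,9R,10S,13S) | C[C@H](CCO)CC[C@@H]1[C@@]2(C)CCCC(C)(C)[C@@H]2CC[C@@]1(C)O | intermediate
27 | 3-phenylpropanoic acid | OC(=O)CCc1ccccc1 | starting material
28 | (13S)-8α-hydroxylabdan-15-yl 3-phenylpropanoate, (5S,8R,9R,10S,13S) | C[C@H](CCOC(=O)CCc1ccccc1)CC[C@@H]1[C@@]2(C)CCCC(C)(C)[C@@H]2CC[C@@]1(C)O | target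

## Step count and risk

Total: 17 steps. Longest linear sequence: 16 steps (steps 2 to 17, from (S)-citronellol); step 1 is a one-step side branch.

Steps most likely to fail:

1. Step 5. The C5 carbonyl lies between two quaternary carbons, so the aldol addition may not proceed under equilibrating acid conditions. Adduct 9 could then accumulate or revert by retro-Michael cleavage, with loss of the C9/C10 configuration. Fallback: the first stage is worked up before acid is added and Michael adduct 9 is isolated. Kinetic deprotonation of its methyl group (LiN(iPr)2, Me3SiCl, THF, −78 °C; the ring ketone and the ester have no α-hydrogen) gives the terminal trimethylsilyl enol ether F1. TiCl4 in CH2Cl2 at −78 °C chelates the β-keto ester and so activates C5; it should close ring B by an intramolecular Mukaiyama aldol addition that does not equilibrate, giving ketol 10. Dehydration with SOCl2 and pyridine at 0 °C then gives enone 11, where the route is rejoined.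

2. Step 7. Deprotonation of the tertiary C8–H may be incomplete, or oxygen transfer to the tetrasubstituted, flanked enolate carbon may be slow, so that the enolate is consumed by the sulfonimine by-product. Fallback: starting from 13, soft enolisation (Me3SiOTf, Et3N, CH2Cl2, 0 °C) gives the trimethylsilyl dienol ether F2; C8 is again the only position that can enolise. Dimethyldioxirane in acetone (−78 to 0 °C) epoxidises the electron-rich C7=C8 enol ether bond from the α-face (Rubottom oxidation) to the silyloxy epoxide F3. Citric acid in MeOH opens it to ketol 15, where the route is rejoined.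

3. Step 8. Hydrogenation of the hindered enone alkene may be slow, or α-face selectivity may be insufficient; the cis-fused 5β-H isomer cannot be corrected by epimerisation. Fallback: starting from 15, dissolving-metal reduction (Li, 2.2 equiv, NH3/THF, −78 °C, no added alcohol, the tertiary hydroxyl acting as internal proton source) forms the dilithium enolate alkoxide F4. Axial protonation of the enone dianion at C5 gives the trans ring fusion for stereoelectronic reasons, independent of catalyst approach. Solid NH4Cl then gives saturated ketol 16, where the route is rejoined. The limited amount of lithium and the low temperature are meant to spare the hindered ester.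

## Further compounds

F1 | step 5 | methyl (1S)-3,3-dimethyl-1-[(4S,7S)-7-methyl-9-(triisopropylsilyloxy)-2-(trimethylsilyloxy)non-1-en-4-yl]-2-oxocyclohexane-1-carboxylate | C[C@H](CCO[Si](C(C)C)(C(C)C)C(C)C)CC[C@@H](CC(=C)O[Si](C)(C)C)[C@@]1(C(=O)OC)CCCC(C)(C)C1=O
F2 | step 7 | methyl (13S)-15-(triisopropylsilyloxy)-7-(trimethylsilyloxy)labda-5,7-dien-20-oate | C[C@H](CCO[Si](C(C)C)(C(C)C)C(C)C)CC[C@H]1C(C)=C(O[Si](C)(C)C)C=C2C(C)(C)CCC[C@]12C(=O)OC
F3 | step 7 | methyl (13S)-7α,8α-epoxy-15-(triisopropylsilyloxy)-7β-(trimethylsilyloxy)labd-5-en-20-oate | C[C@H](CCO[Si](C(C)C)(C(C)C)C(C)C)CC[C@H]1[C@]2(C)O[C@]2(O[Si](C)(C)C)C=C3C(C)(C)CCC[C@]13C(=O)OC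
F4 | step 8 | dilithium 8α-oxido 6-en-7-olate of methyl (13S)-15-(triisopropylsilyloxy)labdan-20-oate (5α-H, not isolated) | C[C@H](CCO[Si](C(C)C)(C(C)C)C(C)C)CC[C@H]1[C@](C)(O[Li])C(O[Li])=C[C@H]2C(C)(C)CCC[C@]12C(=O)OC
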